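**Retrosynthetic overview**
- The target is cut at the C5–C6 sigma bond of its straight, unfunctionalised docosanoyl chain. C6–C22 comes from stearic acid as a heptadecyl radical. C1–C5 comes from an adipic half-ester radical that already carries the C1(=O)–O link to the OCH2CH2 arm of the para-disubstituted benzene ring.
- That half-ester is reached from tyrosol: the phenol oxygen is capped as its acetate, the primary hydroxyl is esterified with mono-tert-butyl adipate, and the tert-butyl group is removed by acidolysis.
- A crossed Kolbe electrolysis then joins the two chains, and mild aminolysis of the aryl acetate uncovers the phenol.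
- No ring is formed at any stage: the only ring, the benzene ring, is bought in tyrosol. There is no stereocentre and no alkene geometry to set.

Key step: step 4

Remark: the acyl chain is numbered from the ester carbonyl (C1) to the terminal methyl (C22); mono-tert-butyl adipate is taken as a purchasable building block.

Step 1
Reactants: 1 tyrosol, 2-(4-hydroxyphenyl)ethanol
Product: 3 4-(2-hydroxyethyl)phenyl acetate, via sodium 4-(2-hydroxyethyl)phenoxide 2 (not isolated)
Conditions: NaOH (1.05 equiv), H2O, 0 °C; then Ac2O (1.1 equiv), 0 °C, 15 min; EtOAc extraction
Reagents that add atoms: acetic anhydride, CC(=O)OC(C)=O; NaOH, [Na+].[OH-] (its sodium is held only in intermediate 2)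
Why: Chattaway-type acylation of a phenoxide: aqueous NaOH deprotonates only the phenol, and the phenoxide oxygen should outrun both the neutral primary hydroxyl and water for the anhydride at 0 °C, so the aryl acetate should form selectively; the acetyl group is installed to make the ring harder to oxidise in the later electrolysis.

Step 2
Reactants: 3 4-(2-hydroxyethyl)phenyl acetate; 4 6-tert-butoxy-6-oxohexanoic acid (adipic acid mono-tert-butyl ester)
Product: 5 tert-butyl 2-(4-acetoxyphenyl)ethyl hexanedioate
Conditions: DCC (1.1 equiv), DMAP (0.1 equiv), CH2Cl2, 0 °C to rt
Reagents that add atoms: none
Why: Steglich esterification: the carbodiimide activates the free carboxyl of 4 and DMAP relays the acyl group to the only free hydroxyl, the primary alcohol of 3, while the tert-butyl ester and the aryl acetate should be spectators under these neutral conditions.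

Step 3
Reactants: 5 tert-butyl 2-(4-acetoxyphenyl)ethyl hexanedioate
Product: 6 6-[2-(4-acetoxyphenyl)ethoxy]-6-oxohexanoic acid (adipic acid mono-2-(4-acetoxyphenyl)ethyl ester)
Conditions: TFA/CH2Cl2 (1:3), 0 °C to rt; evaporation from toluene
Reagents that add atoms: none
Why: Acidolysis of a tert-butyl ester by alkyl–oxygen cleavage through the tert-butyl cation, which leaves as 2-methylpropene; the primary alkyl ester and the aryl acetate cannot ionise in this way and should survive anhydrous TFA, and the acetoxy-deactivated ring should resist tert-butylation.

Step 4
Reactants: 6 6-[2-(4-acetoxyphenyl)ethoxy]-6-oxohexanoic acid; 7 stearic acid (octadecanoic acid)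
Product: 8 2-(4-acetoxyphenyl)ethyl docosanoate
Conditions: 7 (5 equiv) neutralised to ca. 5% with KOH in MeOH, then 6 (1 equiv); undivided cell, smooth Pt foil anode and cathode, 45–50 °C, constant current ca. 0.25 A cm-2, periodic polarity reversal; stopped while the electrolyte is still weakly acidic; filtration, then silica chromatography
Reagents that add atoms: none
Why: At the Pt anode both carboxylates should be discharged by one-electron oxidation and lose CO2, and the resulting heptadecyl and 4-[2-(4-acetoxyphenyl)ethoxycarbonyl]butyl radicals combine in the carboxylate-rich layer at the electrode to form the C5–C6 sigma bond, while the carboxyl protons are reduced to H2 at the cathode. The closest known reaction type is the classical crossed Kolbe electrolysis of a fatty acid with a dicarboxylic acid half-ester. No ring is closed and no stereocentre is created. Cross-coupling has to win over homo-coupling of the valuable half-ester, and the fivefold excess of cheap 7 should secure this by making almost every C5 radical meet a C17 radical; the homo-dimers (non-polar tetratriacontane, largely insoluble, and the more polar symmetrical sebacate diester) should be separable by filtration and chromatography. Radical coupling has to win over further oxidation to cations, which is favoured because both radicals are primary and unbranched with the ester carbonyl four carbons away, and because of the high current density on smooth Pt in a weakly acidic medium. Carboxylate discharge has to win over arene oxidation and ester cleavage: the acetyl group on the phenol oxygen raises the oxidation potential of the ring, the adsorbed carboxylate layer shields the anode, and the acid-buffered methanol (KOH consumed by 7 before 6 is added, electrolysis ended before the bath turns alkaline) should keep both esters from methanolysis.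

Step 5
Reactants: 8 2-(4-acetoxyphenyl)ethyl docosanoate
Product: 9 2-(4-hydroxyphenyl)ethyl docosanoate (target)
Conditions: pyrrolidine (3 equiv), THF, 0 °C to rt; dilute aqueous HCl wash
Reagents that add atoms: none
Why: Chemoselective aminolysis of an aryl ester: the aryloxide is a far better leaving group than an alkoxide, so the secondary amine should take the acetyl group from the phenol oxygen at or below room temperature and leave the unactivated docosanoate ester untouched, in an aprotic solvent that rules out transesterification.

**Compound list**
1 | tyrosol, 2-(4-hydroxyphenyl)ethanol | OCCc1ccc(O)cc1 | starting material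
2 | sodium 4-(2-hydroxyethyl)phenoxide | [Na+].[O-]c1ccc(CCO)cc1 | intermediate
3 | 4-(2-hydroxyethyl)phenyl acetate | CC(=O)Oc1ccc(CCO)cc1 | intermediate
4 | 6-tert-butoxy-6-oxohexanoic acid (adipic acid mono-tert-butyl ester) | CC(C)(C)OC(=O)CCCCC(=O)O | starting material
5 | tert-butyl 2-(4-acetoxyphenyl)ethyl hexanedioate | CC(C)(C)OC(=O)CCCCC(=O)OCCc1ccc(OC(C)=O)cc1 | intermediate
6 | 6-[2-(4-acetoxyphenyl)ethoxy]-6-oxohexanoic acid | OC(=O)CCCCC(=O)OCCc1ccc(OC(C)=O)cc1 | intermediate
7 | stearic acid (octadecanoic acid) | CCCCCCCCCCCCCCCCCC(=O)O | starting material
8 | 2-(4-acetoxyphenyl)ethyl docosanoate | CCCCCCCCCCCCCCCCCCCCCC(=O)OCCc1ccc(OC(C)=O)cc1 | intermediate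
9 | 2-(4-hydroxyphenyl)ethyl docosanoate | CCCCCCCCCCCCCCCCCCCCCC(=O)OCCc1ccc(O)cc1 | target

Total step count: 5. Longest linear sequence: 5 steps (1 to 3 to 5 to 6 to 8 to 9).

**Steps most likely to fail**

Step 4. The electrolysis may fail in several ways: the anode may be passivated by deposited long-chain hydrocarbon, the aryl acetate ring may be oxidised at the Kolbe potential, the esters may be cleaved by methanol where the solution near the cathode turns basic, or the half-ester may be lost to statistical homo-coupling. The fallback keeps the same C5–C6 anodic bond formation but runs it on partners that carry neither the arene nor a labile ester, and forms the ester link afterwards. It sets out from stearic acid 7, which is electrolysed in excess with purchased adipic acid monomethyl ester (6-methoxy-6-oxohexanoic acid) under the same conditions (KOH, MeOH, Pt, 45–50 °C) to give methyl docosanoate F1. Saponification (KOH, EtOH/H2O, reflux; then aqueous HCl) should give docosanoic acid F2. Esterification of F2 with alcohol 3 (DCC, DMAP, CH2Cl2) returns to the route at compound 8.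

Step 1. Discrimination between the phenoxide oxygen and the primary hydroxyl may be incomplete, or the freshly formed aryl acetate may be hydrolysed by hydroxide before extraction, giving mixtures of unacetylated, mono- and diacetylated material. The fallback sets out from tyrosol 1 and half-ester 4 and makes the alkyl ester first. Mitsunobu esterification (PPh3, DIAD, THF, 0 °C to rt) activates only the aliphatic hydroxyl as its alkoxyphosphonium ion, which the carboxylate displaces while the phenol stays free, and should give tert-butyl 2-(4-hydroxyphenyl)ethyl hexanedioate F3. With no competing alcohol left, acetylation of the phenol (Ac2O, pyridine, CH2Cl2, rt) returns to the route at compound 5.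

Step 3. The tert-butyl cation released in the acidolysis may be captured by the arene (ring tert-butylation), or the aryl acetate may be partly lost on prolonged contact with the strong acid. The fallback replaces the acid-labile ester by one that is removed under neutral conditions. It sets out from alcohol 3, which is esterified with purchased adipic acid monobenzyl ester (6-benzyloxy-6-oxohexanoic acid; DCC, DMAP, CH2Cl2) to give benzyl 2-(4-acetoxyphenyl)ethyl hexanedioate F4. Hydrogenolysis of the benzyl ester (H2 at 1 atm, Pd/C, EtOAc, rt), which should leave the homobenzylic alkyl ester and the aryl acetate alone, returns to the route at compound 6.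

**Further compounds**
F1 | step 4 | methyl docosanoate | CCCCCCCCCCCCCCCCCCCCCC(=O)OC
F2 | step 4 | docosanoic acid | CCCCCCCCCCCCCCCCCCCCCC(=O)O
F3 | step 1 | tert-butyl 2-(4-hydroxyphenyl)ethyl hexanedioate | CC(C)(C)OC(=O)CCCCC(=O)OCCc1ccc(O)cc1
F4 | step 3 | benzyl 2-(4-acetoxyphenyl)ethyl hexanedioate | CC(=O)Oc1ccc(CCOC(=O)CCCCC(=O)OCc2ccccc2)cc1
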